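**Plan**

- Retrosynthetic cuts: the two O–Si bonds; the biaryl bond chromene C5–benzofuran C2; the pyran C2–C3 bond; both C=CH2 bonds, back to an O-acetylsalicylaldehyde; then the aryl–prenyl, aryl–I and aryl–CHO bonds, back to 1-bromo-3,5-dimethoxybenzene.
- Forward order: the resorcinol ring is bought and dressed (CHO, I, prenyl, differentiation of the two oxygens); one titanium reagent turns CHO and OAc into vinyl and 2-propenyl ether; acid closes the pyran ring; the intact benzofuran is joined last by Negishi coupling; desilylation ends the route.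
- Enabling feature: chromene C4a lies ortho to O1 and para to O7. Vinyl carbon C3 is therefore nucleophilic and the C4 cation is an oxygen-stabilised benzylic ion. C2 is at the ketone oxidation level, so it can be entered O-bound as an oxocarbenium ion that comes from the carbonyl carbon of an aryl acetate.
- This closure fixes the angular chromene regiochemistry from the aldehyde position and leaves the prenyl group and the second phenol untouched. It is run before the biaryl coupling so that benzofuran C3 cannot trap the C4 cation.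
- Stereochemistry: the target has no stereocentre; the cis C3=C4 alkene is enforced by the six-membered ring.

Key step: step 8

Remark: benzofuran-6-ol and tributyl(3-methylbut-2-en-1-yl)stannane are taken to be purchasable.

**Route**

Step 1
Reactants: 1 1-bromo-3,5-dimethoxybenzene
Product: 3 2-bromo-4,6-dimethoxybenzaldehyde, via aryl iminium chloride 2 (not isolated)
Conditions: POCl3, DMF, 0 °C to 90 °C; then aq. NaOAc
Reagents that add atoms: N,N-dimethylformamide, CN(C)C=O; water, O
Why: Vilsmeier–Haack formylation; the chloroiminium ion should attack mainly the position para to one methoxy group and ortho to the other (next to bromine), and the minor isomer from attack between the methoxy groups should be separable.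

Step 2
Reactants: 3 2-bromo-4,6-dimethoxybenzaldehyde
Product: 4 2-bromo-3-iodo-4,6-dimethoxybenzaldehyde
Conditions: NIS, TFA (cat.), MeCN, rt
Reagents that add atoms: N-iodosuccinimide, O=C1CCC(=O)N1I
Why: Electrophilic aromatic iodination; C3 is para to the 6-methoxy group, ortho to the 4-methoxy group and meta to the aldehyde, and the site between two methoxy groups is disfavoured, as in the 5-iodination of 2,4-dimethoxybenzaldehyde.

Step 3
Reactants: 4 2-bromo-3-iodo-4,6-dimethoxybenzaldehyde
Product: 6 2-bromo-4,6-dihydroxy-3-iodobenzaldehyde, via bis(dibromoboryl) ether 5 (not isolated)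
Conditions: BBr3, CH2Cl2, −78 °C to rt; then ice-water
Reagents that add atoms: none
Why: Lewis-acid cleavage of aryl methyl ethers with BBr3; both ethers are removed here, before any acid-sensitive alkene is present.

Step 4
Reactants: 6 2-bromo-4,6-dihydroxy-3-iodobenzaldehyde
Product: 7 2-bromo-4,6-dihydroxy-3-(3-methylbut-2-en-1-yl)benzaldehyde
Conditions: tributyl(3-methylbut-2-en-1-yl)stannane, Pd(PPh3)4 (5 mol%), DMF, 80 °C
Reagents that add atoms: tributyl(3-methylbut-2-en-1-yl)stannane, CCCC[Sn](CCCC)(CCCC)CC=C(C)C
Why: Migita–Kosugi–Stille coupling; zerovalent palladium should insert into the C–I bond well before the neighbouring C–Br bond, reductive elimination at the primary allyl terminus should give the linear prenyl arene, and the neutral conditions tolerate free phenols and the aldehyde.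

Step 5
Reactants: 7 2-bromo-4,6-dihydroxy-3-(3-methylbut-2-en-1-yl)benzaldehyde
Product: 8 2-bromo-4-{[tert-butyl(dimethyl)silyl]oxy}-6-hydroxy-3-(3-methylbut-2-en-1-yl)benzaldehyde
Conditions: TBSCl (1.05 equiv), imidazole, CH2Cl2, 0 °C
Reagents that add atoms: tert-butyldimethylsilyl chloride, CC(C)(C)[Si](C)(C)Cl
Why: Selective phenol silylation; the 6-OH is held in a hydrogen bond to the aldehyde and is the poorer nucleophile, so one equivalent of silyl chloride should go to the 4-OH next to the prenyl group.

Step 6
Reactants: 8 2-bromo-4-{[tert-butyl(dimethyl)silyl]oxy}-6-hydroxy-3-(3-methylbut-2-en-1-yl)benzaldehyde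
Product: 9 3-bromo-5-{[tert-butyl(dimethyl)silyl]oxy}-2-formyl-4-(3-methylbut-2-en-1-yl)phenyl acetate
Conditions: Ac2O, Et3N, DMAP (cat.), CH2Cl2, 0 °C to rt
Reagents that add atoms: acetic anhydride, CC(=O)OC(C)=O
Why: DMAP-catalysed acylation of the remaining hydrogen-bonded phenol; the acetate supplies the oxygen, C2 and one methyl group of the future pyran ring.

Step 7
Reactants: 9 3-bromo-5-{[tert-butyl(dimethyl)silyl]oxy}-2-formyl-4-(3-methylbut-2-en-1-yl)phenyl acetate
Product: 11 {[3-bromo-4-ethenyl-2-(3-methylbut-2-en-1-yl)-5-(prop-1-en-2-yloxy)phenyl]oxy}(tert-butyl)dimethylsilane, via styrene acetate 10 (not isolated)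
Conditions: Tebbe reagent Cp2Ti(μ-CH2)(μ-Cl)AlMe2 (3 equiv), pyridine (cat.), THF/toluene, −40 °C to rt; then 1 M NaOH, Et2O; chromatography on Et3N-treated silica
Reagents that add atoms: Tebbe reagent, C[Al-]1(C)C[Ti](C2C=CC=C2)(C2C=CC=C2)[Cl+]1
Why: Tebbe methylenation; the titanium methylidene olefinates aldehydes and, unlike phosphorus ylides, aryl esters, so one reagent should give both the styrene and the 2-propenyl ether without cleaving the acetate, and the low temperature should keep the carbene from engaging the alkenes.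

Step 8
Reactants: 11 {[3-bromo-4-ethenyl-2-(3-methylbut-2-en-1-yl)-5-(prop-1-en-2-yloxy)phenyl]oxy}(tert-butyl)dimethylsilane
Product: 14 {[5-bromo-2,2-dimethyl-6-(3-methylbut-2-en-1-yl)-2H-chromen-7-yl]oxy}(tert-butyl)dimethylsilane, via aryl oxocarbenium ion 12 (not isolated), via benzylic cation 13 (not isolated)
Conditions: CSA (10 mol%), 4 Å MS, CH2Cl2, −40 °C to 0 °C; then Et3N
Reagents that add atoms: none
Why: Proposed new method: protonation at the CH2 carbon of the 2-aryloxypropene, by far the most basic π-carbon in 11, gives the aryl oxocarbenium ion 12; its carbenium carbon is attacked by the terminal carbon of the ortho vinyl group to form the C2–C3 bond, and the benzylic cation 13 loses the C3 proton to the sulfonate, which gives the conjugated chromene and returns the acid. The closest known reaction type is the Prins (oxocarbenium–alkene) cyclisation with E1 termination, as in acid-mediated chromene formation from 2-(1-substituted-vinyl)phenols and carbonyl equivalents, run here strictly intramolecularly from a preformed enol ether. The pyran ring closes in a 6-endo-trig mode, equivalent to a 6π closure of the 2-oxonia-triene C3=C4–C4a=C8a–O1=C2, because the 5-exo alternative would give a primary cation. No stereocentre is formed and the C3=C4 alkene is necessarily cis within the ring. The step needs C–C bond formation to outrun hydrolysis, styrene protonation and prenyl participation: the silyloxy oxygen para to C4a and the ring oxygen ortho to it make C3 nucleophilic and stabilise 13, the prenyl group sits para to the reacting oxygen and cannot reach it, and sieves with a catalytic sulfonic acid at low temperature exclude water and stronger protonation.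

Step 9
Reactants: 15 1-benzofuran-6-ol
Product: 16 (1-benzofuran-6-yloxy)(tert-butyl)dimethylsilane
Conditions: TBSCl, imidazole, DMF, rt
Reagents that add atoms: tert-butyldimethylsilyl chloride, CC(C)(C)[Si](C)(C)Cl
Why: Standard silylation of a phenol; the silyl ether tolerates the later lithiation and is removed together with the other one at the end.

Step 10
Reactants: 14 {[5-bromo-2,2-dimethyl-6-(3-methylbut-2-en-1-yl)-2H-chromen-7-yl]oxy}(tert-butyl)dimethylsilane; 16 (1-benzofuran-6-yloxy)(tert-butyl)dimethylsilane
Product: 19 tert-butyl[(2-{7-{[tert-butyl(dimethyl)silyl]oxy}-2,2-dimethyl-6-(3-methylbut-2-en-1-yl)-2H-chromen-5-yl}-1-benzofuran-6-yl)oxy]dimethylsilane, via 2-lithiobenzofuran 17 (not isolated), via benzofuranylzinc chloride 18 (not isolated)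
Conditions: 16, n-BuLi, THF, −78 °C; ZnCl2, −78 °C to rt; then 14, Pd(OAc)2 (5 mol%), SPhos (10 mol%), THF, 60 °C
Reagents that add atoms: none
Why: Negishi coupling; benzofuran is lithiated at C2, its most acidic C–H, the zinc reagent tolerates the silyl ethers and alkenes, and the palladium–SPhos catalyst should couple the di-ortho-substituted, electron-rich aryl bromide with the small 2-furyl-type nucleophile.

Step 11
Reactants: 19 tert-butyl[(2-{7-{[tert-butyl(dimethyl)silyl]oxy}-2,2-dimethyl-6-(3-methylbut-2-en-1-yl)-2H-chromen-5-yl}-1-benzofuran-6-yl)oxy]dimethylsilane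
Product: 20 cathafuran C, 5-(6-hydroxy-1-benzofuran-2-yl)-2,2-dimethyl-6-(3-methylbut-2-en-1-yl)-2H-chromen-7-ol
Conditions: TBAF (2.5 equiv), AcOH (2.5 equiv), THF, 0 °C to rt
Reagents that add atoms: none
Why: Fluoride-mediated cleavage of both aryl silyl ethers; the acetic acid buffer should protect the electron-rich phenols from oxidation as phenoxides and leaves the ortho-prenylphenol and the chromene untouched.

**Compound list**

1 | 1-bromo-3,5-dimethoxybenzene | COc1cc(Br)cc(OC)c1 | starting material
2 | N-[(2-bromo-4,6-dimethoxyphenyl)methylidene]-N-methylmethanaminium chloride | C[N+](C)=Cc1c(Br)cc(OC)cc1OC.[Cl-] | intermediate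
3 | 2-bromo-4,6-dimethoxybenzaldehyde | COc1cc(Br)c(C=O)c(OC)c1 | intermediate
4 | 2-bromo-3-iodo-4,6-dimethoxybenzaldehyde | COc1cc(OC)c(I)c(Br)c1C=O | intermediate
5 | 2-bromo-4,6-bis[(dibromoboranyl)oxy]-3-iodobenzaldehyde | O=Cc1c(Br)c(I)c(OB(Br)Br)cc1OB(Br)Br | intermediate
6 | 2-bromo-4,6-dihydroxy-3-iodobenzaldehyde | O=Cc1c(O)cc(O)c(I)c1Br | intermediate
7 | 2-bromo-4,6-dihydroxy-3-(3-methylbut-2-en-1-yl)benzaldehyde | CC(C)=CCc1c(O)cc(O)c(C=O)c1Br | intermediate
8 | 2-bromo-4-{[tert-butyl(dimethyl)silyl]oxy}-6-hydroxy-3-(3-methylbut-2-en-1-yl)benzaldehyde | CC(C)=CCc1c(O[Si](C)(C)C(C)(C)C)cc(O)c(C=O)c1Br | intermediate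
9 | 3-bromo-5-{[tert-butyl(dimethyl)silyl]oxy}-2-formyl-4-(3-methylbut-2-en-1-yl)phenyl acetate | CC(C)=CCc1c(O[Si](C)(C)C(C)(C)C)cc(OC(C)=O)c(C=O)c1Br | intermediate
10 | 3-bromo-5-{[tert-butyl(dimethyl)silyl]oxy}-2-ethenyl-4-(3-methylbut-2-en-1-yl)phenyl acetate | CC(C)=CCc1c(O[Si](C)(C)C(C)(C)C)cc(OC(C)=O)c(C=C)c1Br | intermediate
11 | {[3-bromo-4-ethenyl-2-(3-methylbut-2-en-1-yl)-5-(prop-1-en-2-yloxy)phenyl]oxy}(tert-butyl)dimethylsilane | CC(C)=CCc1c(O[Si](C)(C)C(C)(C)C)cc(OC(C)=C)c(C=C)c1Br | intermediate
12 | aryl oxocarbenium ion from 11 (camphorsulfonate ion pair), O-aryl propan-2-ylideneoxonium | CC(C)=CCc1c(O[Si](C)(C)C(C)(C)C)cc([O+]=C(C)C)c(C=C)c1Br | intermediate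
13 | 5-bromo-7-{[tert-butyl(dimethyl)silyl]oxy}-2,2-dimethyl-6-(3-methylbut-2-en-1-yl)chroman-4-ylium (camphorsulfonate ion pair) | CC(C)=CCc1c(O[Si](C)(C)C(C)(C)C)cc2OC(C)(C)C[CH+]c2c1Br | intermediate
14 | {[5-bromo-2,2-dimethyl-6-(3-methylbut-2-en-1-yl)-2H-chromen-7-yl]oxy}(tert-butyl)dimethylsilane | CC(C)=CCc1c(O[Si](C)(C)C(C)(C)C)cc2OC(C)(C)C=Cc2c1Br | intermediate
15 | 1-benzofuran-6-ol | Oc1ccc2ccoc2c1 | starting material
16 | (1-benzofuran-6-yloxy)(tert-butyl)dimethylsilane | CC(C)(C)[Si](C)(C)Oc1ccc2ccoc2c1 | intermediate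
17 | (6-{[tert-butyl(dimethyl)silyl]oxy}-1-benzofuran-2-yl)lithium | [Li]c1cc2ccc(O[Si](C)(C)C(C)(C)C)cc2o1 | intermediate
18 | chlorido(6-{[tert-butyl(dimethyl)silyl]oxy}-1-benzofuran-2-yl)zinc | Cl[Zn]c1cc2ccc(O[Si](C)(C)C(C)(C)C)cc2o1 | intermediate
19 | tert-butyl[(2-{7-{[tert-butyl(dimethyl)silyl]oxy}-2,2-dimethyl-6-(3-methylbut-2-en-1-yl)-2H-chromen-5-yl}-1-benzofuran-6-yl)oxy]dimethylsilane | CC(C)=CCc1c(O[Si](C)(C)C(C)(C)C)cc2OC(C)(C)C=Cc2c1-c1cc2ccc(O[Si](C)(C)C(C)(C)C)cc2o1 | intermediate
20 | cathafuran C, 5-(6-hydroxy-1-benzofuran-2-yl)-2,2-dimethyl-6-(3-methylbut-2-en-1-yl)-2H-chromen-7-ol | CC(C)=CCc1c(O)cc2c(c1-c1cc3ccc(O)cc3o1)C=CC(C)(C)O2 | target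

**Step count and risks**

Total step count: 11. Longest linear sequence: 10 steps (steps 1 to 8, then 10 and 11); step 9 prepares the second fragment.

Steps most likely to fail:

1. Step 8 (proposed new method). The oxocarbenium ion may be hydrolysed back to the phenol by traces of water. The electron-rich styrene may be protonated and oligomerise. C–C bond formation may be slow because the vinyl group is twisted out of conjugation by its two ortho neighbours. The fallback uses known chemistry, sets out from 8 and comes back at 14. Heating 8 with (2-methylprop-1-en-1-yl)boronic acid and dibenzylamine in dioxane at 90 °C (Petasis borono-Mannich condensation) should give the racemic dibenzylamino adduct F1. F1 loses the amine on heating to give the ortho-quinone methide F2, which closes by oxa-6π electrocyclisation to 14. In this fallback the ring closes at O1–C2 and the acetate and titanium steps are not needed.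

2. Step 7. The titanium carbene may exchange with the newly formed styrene and then olefinate the neighbouring acetate, closing a 2-methylbenzofuran. The ester methylenation may stop short, or the enol ether may hydrolyse during work-up. The fallback sets out from 8 and comes back at 11. Wittig methylenation of 8 with excess Ph3P=CH2 (from Ph3PCH3Br and KOtBu, THF, 0 °C) should give the 2-vinylphenol F3. Copper-catalysed O-alkenylation of F3 with 2-bromopropene (CuI, N,N-dimethylglycine, Cs2CO3, dioxane, 90 °C, sealed tube) should then give 11.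

3. Step 4. The prenyl group may be transferred through its tertiary terminus to give the reverse-prenyl isomer, or palladium may also insert into the C–Br bond. The fallback sets out from 6 and comes back at 7. Stille coupling of 6 with allyltributylstannane (Pd(PPh3)4, DMF, 80 °C) has no regiochemical ambiguity and should give the allyl arene F4. Cross-metathesis of F4 with excess 2-methylbut-2-ene and the second-generation Grubbs catalyst RuCl2(=CHPh)(H2IMes)(PCy3) in CH2Cl2 at 40 °C should give 7.

**Further compounds**

F1 | step 8 | 3-bromo-5-{[tert-butyl(dimethyl)silyl]oxy}-2-[1-(dibenzylamino)-3-methylbut-2-en-1-yl]-4-(3-methylbut-2-en-1-yl)phenol (racemic) | CC(C)=CCc1c(O[Si](C)(C)C(C)(C)C)cc(O)c(C(C=C(C)C)N(Cc2ccccc2)Cc2ccccc2)c1Br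
F2 | step 8 | 5-bromo-3-{[tert-butyl(dimethyl)silyl]oxy}-4-(3-methylbut-2-en-1-yl)-6-(3-methylbut-2-en-1-ylidene)cyclohexa-2,4-dien-1-one (dienyl chain syn to C=O) | CC(C)=C/C=C1\C(=O)C=C(O[Si](C)(C)C(C)(C)C)C(CC=C(C)C)=C1Br
F3 | step 7 | 3-bromo-5-{[tert-butyl(dimethyl)silyl]oxy}-2-ethenyl-4-(3-methylbut-2-en-1-yl)phenol | CC(C)=CCc1c(O[Si](C)(C)C(C)(C)C)cc(O)c(C=C)c1Br
F4 | step 4 | 2-bromo-4,6-dihydroxy-3-(prop-2-en-1-yl)benzaldehyde | C=CCc1c(O)cc(O)c(C=O)c1Br
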